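A direct plan would keep a purchased benzene ring and close only the pyranone onto it. The aryne from 3,5-dimethoxy-2-(trimethylsilyl)phenyl triflate A1 would insert into the carboxyl C–O bond of the MOM-protected ynoic acid A2 and the ynone phenoxide would cyclise in the same flask to the 5,7-dimethoxychromone A3. BCl3 would then give the dihydroxy chromone A4 by cleaving the peri methyl ether and the MOM acetal, and cross-metathesis with acrylic acid would finish the chain. Its weakest steps would be:
- the carbamoylation, ortho-silylation and triflation that arm the phenol as A1, three steps that add no complexity;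
- the aryne insertion, where the carboxylate would have to add to one end of an unsymmetrical aryne and the acyl shift outrun protonation at 125 °C;
- the closing pair, a peri-demethylation that must tell two methyl ethers apart and a metathesis with acrylic acid on a chelating hydroxychromone with free OH groups, where catalyst inhibition would be expected.

The new route builds ring A last, onto a 4-pyranone that already carries the stereodefined side chain. A pyranon-2-yl diazomethyl ketone and methoxyacetylene would give the benzo ring in one operation, by photochemical Wolff rearrangement, ketene–alkyne [2+2] cycloaddition, four-electron ring opening and six-electron electrocyclization. C5 with its free peri hydroxyl would come from the ketene carbonyl, C6 and C7–OMe from the alkyne, C8 from the diazo carbon, and C8a=C4a from the pyranone C2=C3 bond. The meta-dioxygenated ring A with unsubstituted C6 and C8 is exactly what this annulation delivers, so no aryne precursor, no demethylation and no metathesis is needed. A dioxinone provides both the stereocentre and the pyranone.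

Key step: step 7

Assumption: hept-6-enal, the bis(trimethylsilyl) derivative of pyruvic acid and the tert-butyl ylide are taken as purchasable, and the ligand enantiomer of the aldol step is defined by the aldehyde face it must leave open (Si), to be confirmed on the aldol product by Mosher ester analysis.

Step 1
Reactants: 1 2,2,6-trimethyl-4H-1,3-dioxin-4-one
Product: 2 [(2,2-dimethyl-6-methylidene-6H-1,3-dioxin-4-yl)oxy]trimethylsilane
Conditions: LiN(i-Pr)2 (1.1 equiv), THF, −78 °C; Me3SiCl (1.2 equiv), −78 → 0 °C; filtration, distillation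
Reagents that add atoms: chlorotrimethylsilane, C[Si](C)(C)Cl
Why: Kinetic γ-deprotonation of the vinylogous ester and O-silylation of the extended enolate (silyl dienol ether formation) should give the nucleophile for the vinylogous aldol step.

Step 2
Reactants: 2 [(2,2-dimethyl-6-methylidene-6H-1,3-dioxin-4-yl)oxy]trimethylsilane; 3 hept-6-enal
Product: 5 6-[(2R)-2-hydroxyoct-7-en-1-yl]-2,2-dimethyl-4H-1,3-dioxin-4-one, via trimethylsilyl ether 4 (not isolated)
Conditions: Ti(Oi-Pr)4 (3 mol%), Schiff base of 2-amino-2′-hydroxy-1,1′-binaphthyl and 3-bromo-5-tert-butylsalicylaldehyde (3 mol%, the enantiomer that leaves the Si face of the aldehyde open), 3,5-di-tert-butylsalicylic acid (3 mol%), Et2O, 0 °C; then CF3CO2H (10%), THF/H2O, 0 °C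
Reagents that add atoms: none
Why: In this catalytic enantioselective vinylogous Mukaiyama aldol addition the chiral tetravalent titanium complex binds the aldehyde, the γ-carbon of the dienol ether adds to its Si face through an open transition state, which sets the (R)-carbinol, and mild acid removes the transferred silyl group.

Step 3
Reactants: 5 6-[(2R)-2-hydroxyoct-7-en-1-yl]-2,2-dimethyl-4H-1,3-dioxin-4-one
Product: 6 6-[(2R)-2-(tert-butyldimethylsilyloxy)oct-7-en-1-yl]-2,2-dimethyl-4H-1,3-dioxin-4-one
Conditions: t-BuMe2SiCl (1.3 equiv), imidazole (2.5 equiv), DMF, rt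
Reagents that add atoms: tert-butyldimethylsilyl chloride, CC(C)(C)[Si](C)(C)Cl
Why: Silyl ether formation masks the hydroxyl, which would otherwise trap the acylketene of the next step as a six-membered lactone and later quench the ketene of the key step, and it does not touch the stereocentre.

Step 4
Reactants: 6 6-[(2R)-2-(tert-butyldimethylsilyloxy)oct-7-en-1-yl]-2,2-dimethyl-4H-1,3-dioxin-4-one; 7 trimethylsilyl 2-(trimethylsilyloxy)prop-2-enoate (2.5 equiv)
Product: 10 6-[(2R)-2-(tert-butyldimethylsilyloxy)oct-7-en-1-yl]-4-oxo-4H-pyran-2-carboxylic acid, via acylketene 8 (not isolated), via dihydropyranone cycloadduct 9 (not isolated)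
Conditions: toluene, 110 °C, acetone distilled off; then CF3CO2H (3 equiv), CH2Cl2, 0 °C; H2O
Reagents that add atoms: none
Why: Retro-[4+2] loss of acetone should give the acylketene, which as an electron-poor 1-oxadiene undergoes hetero-Diels–Alder cycloaddition with the silyl enol ether (CH2 to the ketene carbon, ketone oxygen to the silyloxy carbon), and acid-induced loss of trimethylsilanol with hydrolysis of the silyl ester gives the 4-pyranone acid with the stereocentre untouched.

Step 5
Reactants: 10 6-[(2R)-2-(tert-butyldimethylsilyloxy)oct-7-en-1-yl]-4-oxo-4H-pyran-2-carboxylic acid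
Product: 12 2-(2-diazoacetyl)-6-[(2R)-2-(tert-butyldimethylsilyloxy)oct-7-en-1-yl]-4H-pyran-4-one, via mixed anhydride 11 (not isolated)
Conditions: i-BuOCOCl (1.1 equiv), N-methylmorpholine (1.1 equiv), THF, −15 °C; CH2N2 (3 equiv, Et2O), −15 → 0 °C; AcOH quench
Reagents that add atoms: diazomethane, C=[N+]=[N-]
Why: Acylation of diazomethane by the mixed carbonic anhydride (first stage of the Arndt–Eistert sequence) should give the diazomethyl ketone under near-neutral conditions that spare the silyl ether, the pyranone carbonyl and the unactivated alkene.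

Step 6
Reactants: 13 2-chloro-1,1-dimethoxyethane
Product: 15 methoxyacetylene (methoxyethyne), via sodium methoxyacetylide 14 (not isolated)
Conditions: NaNH2 (3.2 equiv), liquid NH3, −33 °C; cold aq. NaCl; distillation (b.p. about 23 °C) into cold ClCH2CH2Cl
Reagents that add atoms: none
Why: Two successive base-induced β-eliminations (loss of methanol, then of HCl) should give the ynol ether, which is held as its sodium acetylide until the aqueous quench.

Step 7
Reactants: 12 2-(2-diazoacetyl)-6-[(2R)-2-(tert-butyldimethylsilyloxy)oct-7-en-1-yl]-4H-pyran-4-one; 15 methoxyacetylene (4 equiv)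
Product: 19 2-[(2R)-2-(tert-butyldimethylsilyloxy)oct-7-en-1-yl]-5-hydroxy-7-methoxy-4H-chromen-4-one, via pyranonylketene 16 (not isolated), via methoxycyclobutenone 17 (not isolated), via dienylketene 18 (not isolated)
Conditions: ClCH2CH2Cl (0.03 M), hν (350–365 nm, Pyrex), 10–15 °C, closed vessel, until N2 evolution ends; then 80 °C, 3 h
Reagents that add atoms: none
Why: Light should expel N2 from 12 with 1,2-shift of the pyranonyl group (Wolff rearrangement) to give ketene 16, the nucleophilic terminal carbon of methoxyacetylene then attacks the ketene carbonyl carbon and the zwitterion closes to cyclobutenone 17 ([2+2] cycloaddition), and 17 opens by reversible four-electron electrocyclic ring opening to dienylketene 18. The closest known reaction type is the Danheiser benzannulation of aryl, heteroaryl and alkenyl diazomethyl ketones with alkoxy- and silyloxyalkynes, in which the same cascade fuses a phenol ring onto the unsaturated group of the diazo ketone. Ring A closes by thermal disrotatory six-electron electrocyclization of 18 across the pyranone C2=C3 bond, which forms C4a–C5 (chromone numbering) after C5–C6 and C7–C8 were made in the cycloaddition and C8–C8a in the Wolff shift, and tautomerization of the cyclohexadienone gives the phenol, held by its hydrogen bond to the C4 carbonyl. No stereocentre is formed, because the sp3 carbons of 17 and of the dienone vanish on aromatization, and the silyloxy-bearing (R)-centre is a remote spectator. The step needs three selectivities: the regiochemistry of the [2+2] addition, secured by the polarization of the ynol ether, which places OMe meta to the new OH (C7 and C5) and leaves C6 and C8 unsubstituted; closure at the right ring atom, secured because the ketene-bearing pyranone carbon has only one carbon neighbour, the nucleophilic α-carbon of the vinylogous ester, which is matched to the electrophilic ketene carbon; and capture of the ketene by the alkyne before anything else, secured by its low stationary concentration, by excess alkyne, by the absence of O–H groups and by light that the pyranone chromophore absorbs only weakly.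

Step 8
Reactants: 19 2-[(2R)-2-(tert-butyldimethylsilyloxy)oct-7-en-1-yl]-5-hydroxy-7-methoxy-4H-chromen-4-one
Product: 21 (6R)-6-(tert-butyldimethylsilyloxy)-7-(5-hydroxy-7-methoxy-4-oxo-4H-chromen-2-yl)heptanal, via vicinal diol 20 (not isolated)
Conditions: OsO4 (2 mol%), NaIO4 (4 equiv), 2,6-lutidine (2 equiv), dioxane/H2O (3:1), rt
Reagents that add atoms: osmium tetroxide, O=[Os](=O)(=O)=O (its oxygen is replenished by sodium periodate, [Na+].[O-]I(=O)(=O)=O)
Why: In this Lemieux–Johnson oxidative cleavage the monosubstituted alkene should be dihydroxylated far faster than the electron-poor trisubstituted C2=C3 bond of the chromone, periodate cleaves the diol to the aldehyde, and the hydrogen-bonded phenol and the silyl ether are inert.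

Step 9
Reactants: 21 (6R)-6-(tert-butyldimethylsilyloxy)-7-(5-hydroxy-7-methoxy-4-oxo-4H-chromen-2-yl)heptanal; 22 tert-butyl (triphenylphosphoranylidene)acetate (1.3 equiv)
Product: 23 tert-butyl (2E,8R)-8-(tert-butyldimethylsilyloxy)-9-(5-hydroxy-7-methoxy-4-oxo-4H-chromen-2-yl)non-2-enoate
Conditions: CH2Cl2, rt
Reagents that add atoms: none
Why: Wittig olefination with a stabilised ylide should give the (E)-enoate through the favoured trans-oxaphosphetane, and the non-basic ylide should not trigger β-elimination of the silyloxy group or react with the phenol.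

Step 10
Reactants: 23 tert-butyl (2E,8R)-8-(tert-butyldimethylsilyloxy)-9-(5-hydroxy-7-methoxy-4-oxo-4H-chromen-2-yl)non-2-enoate
Product: 24 penithochromone T, (2E,8R)-8-hydroxy-9-(5-hydroxy-7-methoxy-4-oxo-4H-chromen-2-yl)non-2-enoic acid
Conditions: CF3CO2H/CH2Cl2/H2O (10:10:1), 0 °C → rt; then aq. NaHCO3/MeOH (cleaves any trifluoroacetate), acidify to pH 3
Reagents that add atoms: none
Why: Acidolysis should cleave the tert-butyl ester through the tert-butyl cation and solvolyse the secondary silyl ether at silicon, so the C–O bond of the stereocentre and the (E)-alkene are not touched, and the seven-membered oxa-Michael closure onto the enoate is too slow to compete.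

Compound list
1 | 2,2,6-trimethyl-4H-1,3-dioxin-4-one | CC1=CC(=O)OC(C)(C)O1 | starting material
2 | [(2,2-dimethyl-6-methylidene-6H-1,3-dioxin-4-yl)oxy]trimethylsilane | C=C1C=C(O[Si](C)(C)C)OC(C)(C)O1 | intermediate
3 | hept-6-enal | C=CCCCCC=O | starting material
4 | 2,2-dimethyl-6-[(2R)-2-(trimethylsilyloxy)oct-7-en-1-yl]-4H-1,3-dioxin-4-one | CC1(C)OC(C[C@H](O[Si](C)(C)C)CCCCC=C)=CC(=O)O1 | intermediate (not isolated)
5 | 6-[(2R)-2-hydroxyoct-7-en-1-yl]-2,2-dimethyl-4H-1,3-dioxin-4-one | CC1(C)OC(C[C@H](O)CCCCC=C)=CC(=O)O1 | intermediate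
6 | 6-[(2R)-2-(tert-butyldimethylsilyloxy)oct-7-en-1-yl]-2,2-dimethyl-4H-1,3-dioxin-4-one | CC1(C)OC(C[C@H](O[Si](C)(C)C(C)(C)C)CCCCC=C)=CC(=O)O1 | intermediate
7 | trimethylsilyl 2-(trimethylsilyloxy)prop-2-enoate | C=C(O[Si](C)(C)C)C(=O)O[Si](C)(C)C | starting material
8 | (5R)-5-(tert-butyldimethylsilyloxy)undeca-1,10-diene-1,3-dione (acylketene) | O=C=CC(=O)C[C@H](O[Si](C)(C)C(C)(C)C)CCCCC=C | intermediate (not isolated)
9 | trimethylsilyl 6-[(2R)-2-(tert-butyldimethylsilyloxy)oct-7-en-1-yl]-4-oxo-2-(trimethylsilyloxy)-3,4-dihydro-2H-pyran-2-carboxylate, both C2 epimers | O=C1CC(O[Si](C)(C)C)(C(=O)O[Si](C)(C)C)OC(C[C@H](O[Si](C)(C)C(C)(C)C)CCCCC=C)=C1 | intermediate (not isolated)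
10 | 6-[(2R)-2-(tert-butyldimethylsilyloxy)oct-7-en-1-yl]-4-oxo-4H-pyran-2-carboxylic acid | OC(=O)c1cc(=O)cc(C[C@H](O[Si](C)(C)C(C)(C)C)CCCCC=C)o1 | intermediate
11 | mixed anhydride of 10 with isobutyl hydrogen carbonate | CC(C)COC(=O)OC(=O)c1cc(=O)cc(C[C@H](O[Si](C)(C)C(C)(C)C)CCCCC=C)o1 | intermediate (not isolated)
12 | 2-(2-diazoacetyl)-6-[(2R)-2-(tert-butyldimethylsilyloxy)oct-7-en-1-yl]-4H-pyran-4-one | [N-]=[N+]=CC(=O)c1cc(=O)cc(C[C@H](O[Si](C)(C)C(C)(C)C)CCCCC=C)o1 | intermediate
13 | 2-chloro-1,1-dimethoxyethane (chloroacetaldehyde dimethyl acetal) | COC(CCl)OC | starting material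
14 | sodium methoxyacetylide | COC#C[Na] | intermediate (not isolated)
15 | methoxyacetylene (methoxyethyne) | COC#C | intermediate
16 | 6-[(2R)-2-(tert-butyldimethylsilyloxy)oct-7-en-1-yl]-2-(2-oxoethenyl)-4H-pyran-4-one (pyranonylketene) | O=C=Cc1cc(=O)cc(C[C@H](O[Si](C)(C)C(C)(C)C)CCCCC=C)o1 | intermediate (not isolated)
17 | 3-methoxy-4-{6-[(2R)-2-(tert-butyldimethylsilyloxy)oct-7-en-1-yl]-4-oxo-4H-pyran-2-yl}cyclobut-2-en-1-one, both C4 epimers | COC1=CC(=O)C1c1cc(=O)cc(C[C@H](O[Si](C)(C)C(C)(C)C)CCCCC=C)o1 | intermediate (not isolated)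
18 | (3E)-3-methoxy-4-{6-[(2R)-2-(tert-butyldimethylsilyloxy)oct-7-en-1-yl]-4-oxo-4H-pyran-2-yl}buta-1,3-dien-1-one (dienylketene, ketene and pyranone cis) | O=C=C/C(OC)=C\c1cc(=O)cc(C[C@H](O[Si](C)(C)C(C)(C)C)CCCCC=C)o1 | intermediate (not isolated)
19 | 2-[(2R)-2-(tert-butyldimethylsilyloxy)oct-7-en-1-yl]-5-hydroxy-7-methoxy-4H-chromen-4-one | COc1cc(O)c2c(=O)cc(C[C@H](O[Si](C)(C)C(C)(C)C)CCCCC=C)oc2c1 | intermediate
20 | 2-[(2R)-2-(tert-butyldimethylsilyloxy)-7,8-dihydroxyoctyl]-5-hydroxy-7-methoxy-4H-chromen-4-one, both C7 epimers | COc1cc(O)c2c(=O)cc(C[C@H](O[Si](C)(C)C(C)(C)C)CCCCC(O)CO)oc2c1 | intermediate (not isolated)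
21 | (6R)-6-(tert-butyldimethylsilyloxy)-7-(5-hydroxy-7-methoxy-4-oxo-4H-chromen-2-yl)heptanal | COc1cc(O)c2c(=O)cc(C[C@H](O[Si](C)(C)C(C)(C)C)CCCCC=O)oc2c1 | intermediate
22 | tert-butyl (triphenylphosphoranylidene)acetate | CC(C)(C)OC(=O)C=P(c1ccccc1)(c1ccccc1)c1ccccc1 | starting material
23 | tert-butyl (2E,8R)-8-(tert-butyldimethylsilyloxy)-9-(5-hydroxy-7-methoxy-4-oxo-4H-chromen-2-yl)non-2-enoate | COc1cc(O)c2c(=O)cc(C[C@H](O[Si](C)(C)C(C)(C)C)CCCC/C=C/C(=O)OC(C)(C)C)oc2c1 | intermediate
24 | penithochromone T, (2E,8R)-8-hydroxy-9-(5-hydroxy-7-methoxy-4-oxo-4H-chromen-2-yl)non-2-enoic acid | COc1cc(O)c2c(=O)cc(C[C@H](O)CCCC/C=C/C(=O)O)oc2c1 | target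

Total step count: 10. Longest linear sequence: 9 steps (steps 1 to 5 and 7 to 10); step 6 is a one-step side branch.

Steps most likely to fail

Step 7. The photochemical cascade may stall or divert: the pyranone chromophore may compete for light and react on its own, or the ketene may be consumed before it meets the alkyne. The fallback sets out from 12 and generates the same ketene in the dark, in separate, controllable stages.
- Wolff rearrangement of 12 with AgO2CPh (monovalent silver) and Et3N in aqueous THF would give the homologous acid {6-[(2R)-2-(tert-butyldimethylsilyloxy)oct-7-en-1-yl]-4-oxo-4H-pyran-2-yl}acetic acid F1.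
- 1-Chloro-N,N,2-trimethylprop-1-en-1-amine would convert F1 under neutral conditions into {6-[(2R)-2-(tert-butyldimethylsilyloxy)oct-7-en-1-yl]-4-oxo-4H-pyran-2-yl}acetyl chloride F2.
- Dehydrochlorination of F2 with Et3N in the presence of excess 15 at 0 °C would give cyclobutenone 17, this time isolated and purified.
- Heating 17 in toluene at 80–110 °C would complete the ring expansion, and the fallback comes back to the route at 19.

Step 4. The enol ether 7 carries an acceptor group and may add too slowly, so that the acylketene dimerises or transfers silicon instead of cyclising. The fallback sets out from 6 and uses a simple, well-behaved enol ether.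
- Thermolysis of 6 with 2-methoxypropene (toluene, 110 °C, closed vessel) would give 6-[(2R)-2-(tert-butyldimethylsilyloxy)oct-7-en-1-yl]-2-methoxy-2-methyl-2,3-dihydro-4H-pyran-4-one F3.
- Catalytic TsOH would eliminate methanol to 2-[(2R)-2-(tert-butyldimethylsilyloxy)oct-7-en-1-yl]-6-methyl-4H-pyran-4-one F4.
- Kinetic deprotonation of the unhindered methyl group with LiN(SiMe3)2 at −78 °C and carboxylation with CO2 would give {6-[(2R)-2-(tert-butyldimethylsilyloxy)oct-7-en-1-yl]-4-oxo-4H-pyran-2-yl}acetic acid F1.
- F1 would be carried through {6-[(2R)-2-(tert-butyldimethylsilyloxy)oct-7-en-1-yl]-4-oxo-4H-pyran-2-yl}acetyl chloride F2 and cyclobutenone 17 as described for step 7, so this fallback comes back to the route at 19 and bypasses 10 and 12.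

Step 2. Facial selectivity may be insufficient with an unbranched aliphatic aldehyde, and the sense of induction is assigned only by analogy. The fallback sets out from 3 and sets the carbinol by a hydrogenation of textbook sense.
- Roskamp homologation of 3 with methyl diazoacetate and SnCl2 would give methyl 3-oxonon-8-enoate F5.
- Noyori hydrogenation with RuCl2[(R)-BINAP] (divalent ruthenium) in MeOH at low H2 pressure, where the chelating keto ester should be reduced much faster than the remote alkene, would give methyl (3R)-3-hydroxynon-8-enoate F6.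
- Silylation (t-BuMe2SiCl, imidazole) would give methyl (3R)-3-(tert-butyldimethylsilyloxy)non-8-enoate F7.
- Claisen condensation with the lithium enolate of tert-butyl acetate (from LiN(i-Pr)2, 2.5 equiv, −78 → −40 °C) would give tert-butyl (5R)-5-(tert-butyldimethylsilyloxy)-3-oxoundec-10-enoate F8.
- Heating F8 with 7 in toluene at 110 °C would expel tert-butanol to the same acylketene 8, so the fallback comes back to the route at 10 after the acid work-up of step 4.

Further compounds
F1 | step 7 | {6-[(2R)-2-(tert-butyldimethylsilyloxy)oct-7-en-1-yl]-4-oxo-4H-pyran-2-yl}acetic acid | OC(=O)Cc1cc(=O)cc(C[C@H](O[Si](C)(C)C(C)(C)C)CCCCC=C)o1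
F2 | step 7 | {6-[(2R)-2-(tert-butyldimethylsilyloxy)oct-7-en-1-yl]-4-oxo-4H-pyran-2-yl}acetyl chloride | ClC(=O)Cc1cc(=O)cc(C[C@H](O[Si](C)(C)C(C)(C)C)CCCCC=C)o1
F3 | step 4 | 6-[(2R)-2-(tert-butyldimethylsilyloxy)oct-7-en-1-yl]-2-methoxy-2-methyl-2,3-dihydro-4H-pyran-4-one | COC1(C)CC(=O)C=C(C[C@H](O[Si](C)(C)C(C)(C)C)CCCCC=C)O1
F4 | step 4 | 2-[(2R)-2-(tert-butyldimethylsilyloxy)oct-7-en-1-yl]-6-methyl-4H-pyran-4-one | Cc1cc(=O)cc(C[C@H](O[Si](C)(C)C(C)(C)C)CCCCC=C)o1
F5 | step 2 | methyl 3-oxonon-8-enoate | COC(=O)CC(=O)CCCCC=C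
F6 | step 2 | methyl (3R)-3-hydroxynon-8-enoate | COC(=O)C[C@H](O)CCCCC=C
F7 | step 2 | methyl (3R)-3-(tert-butyldimethylsilyloxy)non-8-enoate | COC(=O)C[C@H](O[Si](C)(C)C(C)(C)C)CCCCC=C
F8 | step 2 | tert-butyl (5R)-5-(tert-butyldimethylsilyloxy)-3-oxoundec-10-enoate | CC(C)(C)OC(=O)CC(=O)C[C@H](O[Si](C)(C)C(C)(C)C)CCCCC=C
A1 | direct plan | 3,5-dimethoxy-2-(trimethylsilyl)phenyl trifluoromethanesulfonate | COc1cc(OC)c([Si](C)(C)C)c(OS(=O)(=O)C(F)(F)F)c1
A2 | direct plan | (5R)-5-(methoxymethoxy)undec-10-en-2-ynoic acid | OC(=O)C#CC[C@H](OCOC)CCCCC=C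
A3 | direct plan | 5,7-dimethoxy-2-[(2R)-2-(methoxymethoxy)oct-7-en-1-yl]-4H-chromen-4-one | COc1cc(OC)c2c(=O)cc(C[C@H](OCOC)CCCCC=C)oc2c1
A4 | direct plan | 5-hydroxy-2-[(2R)-2-hydroxyoct-7-en-1-yl]-7-methoxy-4H-chromen-4-one | COc1cc(O)c2c(=O)cc(C[C@H](O)CCCCC=C)oc2c1
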